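**Assumption:** compounds 1, 10, 13, 14 and 21 are taken as purchasable. The target has no stereocentre, and the alkene geometry of 23 is erased in step 12.

## Analysis of the target

The target is a macrocyclic bis(bibenzyl) quinone in which four six-membered carbocycles are joined into one 18-membered ring. Ring A is a 2-methoxy-1,4-benzoquinone (carbonyls at C1 and C4, OMe at C2, H at C3), ring B a para-phenylene, ring C a benzene with a free phenol at C6, and ring D a meta-phenylene. The links are a CH2CH2 bridge from ring A C6 to ring B C4, a diaryl ether from ring B C1 to ring C C1, a CH2CH2 bridge from ring C C3 to ring D C3, and an ether from ring D C1 to ring A C5. There is no stereocentre, so the problem is one of connectivity, regiochemistry and ring closure. The sensitive groups are the quinone and the ring C phenol: the quinone is reduced by hydrogen and low-valent metals, its C2–OMe and C5–OAr are vinylogous esters open to addition–elimination (attack at C5 would cut the macrocycle), and the phenol is itself oxidisable. Two things make the synthesis hard: ring A is pentasubstituted, with its carbon substituent between two different oxygens, and the 18-membered ring must be closed against oligomerisation without any rigid turn. The plan rests on the bridge between ring C C3 and ring D C3, two unbranched sp3 carbons flanked by two aryl carbons. Taken back to an E-alkene, this bridge is the sum of two aryl electrophiles and one ethene-1,2-diyl dianion, so both aryl–carbon bonds and the macrocycle can be made in one palladium-catalysed operation.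

## Retrosynthetic reasoning

**25 to 24.** The quinone is taken back first: the C4 carbonyl of ring A becomes a methyl ether and the C1 carbonyl a free phenol, which gives bisphenol 24. A quinone would not survive zerovalent palladium, stannanes, hydrogen or the basic ether couplings, whereas its para-methoxyphenol form is inert to all of them. The forward reaction has to oxidise ring A and leave the ring C phenol alone; the para oxygen of ring A, absent from ring C, should make that possible.

**24 to 23.** The ring C C3–ring D C3 bridge is dehydrogenated and both phenols are benzylated, giving the macrocyclic E-stilbene 23. Nothing is cut, but one forward hydrogenation then does three jobs: it saturates the alkene and frees both phenols.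

**23 to 20 and 21.** The macrocycle is opened by cutting both aryl–vinyl bonds, ring C C3–CH and CH–ring D C3. This leaves open-chain 20, with a triflate on ring C C3 and a bromine on ring D C3, and distannane 21 as the two-carbon piece. The two diaryl ethers and the ring A–ring B bridge were also candidates for ring closure, but each would need a final coupling between two different, highly functionalised ends, one of them on crowded ring A. Here the ends are two plain aryl electrophiles and the linker is symmetric. The forward reaction must make two C–C bonds in order, the second intramolecularly, and vinylstannane 22 is the species that has to cyclise faster than it oligomerises.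

**20 to 12 and 18.** Compound 20 is divided at the bond between ring B C4 and its benzylic CH2, into styrene 12 (rings A and D) and aryl iodide 18 (rings B and C). This is the most convergent cut, leaves one diaryl ether in each half, and puts boron on the hindered side and the halide on unhindered ring B. The forward hydroboration and Suzuki–Miyaura coupling must pick the C–I bond of 18 out of three carbon–(pseudo)halogen bonds; the two it spares are the ones step 11 needs.

**18 to 13 and 14.** The triflate of 18 is taken back to phenol 17, the phenol to the aldehyde of 15 (Dakin-type oxidation), and the ring B–O bond of 15 is cut to give 13 and 14. Ring C is thus bought with all three substituents in place, the aldehyde of 13 serving as a masked phenol para to the benzyl ether. The oxidation is done on this small fragment, before electron-rich ring A is present.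

**12 to 9 and 10.** The vinyl group of 12 comes from the aldehyde of 11 by methylenation, and the ring D–O bond of 11 is cut to give salicylaldehyde 9 and dihalide 10. The ether is made at this stage because the free phenol of 9 is needed beforehand to direct the formylation, and the iodine of 10 lets copper couple selectively and keep the bromine.

**9 to 1.** In 1 the two methoxy groups already flank the one ring hydrogen that survives (ring A C3–H), the formyl carbon marks C1 and the bromine marks C5; only C6 between them lacks its carbon. Backwards, the formyl group of 9 is removed from C6 (ortho-formylation of phenol 7), the phenol of 7 goes back to bromide 4 (lithiation, borylation, oxidation), the benzyl ether of 4 to phenol 3, and the phenol of 3 to the aldehyde of 1 (Dakin-type oxidation). The first oxygen is benzylated before the second is created, which is how the two oxygens flanking C6 are told apart.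

## Alternatives that were turned down

**Alternative 1:** Moore ring expansion of a squarate adduct.
- Disconnection: ring A itself. The C1–C2 and C3–H bonds of the quinone are cut, leading to the macrocyclic 4-hydroxy-4-(methoxyethynyl)cyclobutenone A2 and, one step further back, to the macrocyclic cyclobutenedione A3 and a methoxyethynyl anion equivalent.
- Forward key step: A2 is heated. 4π-Electrocyclic opening gives an enynyl ketene, the ketene carbon bonds to the methoxy-bearing alkyne carbon, the hydroxyl hydrogen moves to C3, and quinone A1 (the ring C benzyl ether of the target) results.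
- For: every substituent of ring A is placed by construction, so no ring oxygens have to be told apart and no phenol is oxidised beside another. On this point it is stronger than the chosen plan. The 1,2-addition to A3 should also go the right way, at the carbonyl next to the aryloxy-bearing carbon, because the other carbonyl is a vinylogous ester.
- Against: the ring expansion does not close the macrocycle, so A3 must first be cyclised around a strained, electrophilic dione whose aryloxy group is a leaving group. An oxygen substituent on the alkyne terminus stabilises the vinyl radical of the competing five-membered closure, so an alkylidenecyclopentenedione is a likely side product. A1 still needs debenzylation on the quinone, where hydrogenolysis reduces ring A and Lewis acids threaten the C5 aryloxy link.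
- Comparison: with the squarate chemistry, a separate macrocyclisation and the deprotection it is not shorter. The chosen plan gives up the ring A construction but buys ring A nearly complete in 1, and its ring closure also builds the ring C–ring D bridge.

**Alternative 2:** oxidative phenol coupling.
- Disconnection: the diaryl ether bond between the ring B oxygen and ring C C1, leading to open-chain quinone A5 with a 2,6-dichlorophenol as ring B and a 2,6-dibromophenol as ring C.
- Forward key step: Tl(NO3)3 (trivalent thallium) oxidises the dibromophenol, the ring B phenol oxygen adds to its bromine-bearing ortho carbon, and zinc reduces the dienone with loss of that bromine to give halogenated macrocycle A4.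
- For: the ring is closed at the bond that phenol coupling forms most naturally, and the halogen pattern decides which phenol is oxidised and which attacks. It needs no palladium, no tin and no protecting groups on rings B and C, and on these points it is stronger than the chosen plan.
- Against: A4 still carries two chlorines and one bromine, whose removal needs forcing hydrogenolysis that also reduces the quinone. The quinone of A5 must pass through a stoichiometric thallium oxidant and zinc, which reduces it, so a re-oxidation is added. A5 itself requires both CH2CH2 bridges and the ring A–ring D ether to be built with four aryl halogens as passengers.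
- Comparison: three halogens are put in and taken out again, so step economy is worse. In the chosen plan both leaving groups are consumed in the ring closure, and the only reduction is also the global deprotection.

**Alternative 3:** photo-Fries ring contraction.
- Disconnection: the ring A C6–CH2 bond in its oxidised form, C6–C(=O), with the acyl group moved back to the ring A C1 oxygen, giving 20-membered aryl ester A7.
- Forward key step: irradiation at 254 nm cleaves the O–acyl bond of A7, and recombination of the caged radical pair at C6 gives 18-membered ortho-hydroxyaryl ketone A6.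
- For: the ring is first closed by a macrolactonisation, which is a more dependable ring closure than a double cross-coupling; on this point it is stronger than the chosen plan. The crowded C6–C bond is then formed intramolecularly at the only free position next to the phenol oxygen, and the C1 phenol emerges free for the quinone oxidation.
- Against: the acyl radical is an arylacetyl radical, which loses carbon monoxide quickly; the resulting benzyl radical recombines to a diarylmethane or a benzyl aryl ether of the wrong ring size. A7 has further chromophores absorbing at 254 nm, including a benzyl aryl ether. A6 carries a ketone that must afterwards be reduced to CH2 next to an electron-rich phenol.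
- Comparison: the chosen plan makes the ring A–ring B bridge at the right oxidation level in one thermal coupling (step 10) and needs no photochemistry or deoxygenation.

Key step: step 11

## Route

**Step 1**  
Reactants: 1 5-bromo-2,4-dimethoxybenzaldehyde  
Product: 3 5-bromo-2,4-dimethoxyphenol, via aryl formate 2 (not isolated)  
Conditions: mCPBA, CH2Cl2, 0 °C to rt; aq Na2S2O3/NaHCO3 wash; then K2CO3 (cat.), MeOH, rt  
Reagents that add atoms: mCPBA (3-chloroperoxybenzoic acid), O=C(OO)c1cccc(Cl)c1  
Why: Dakin-type Baeyer–Villiger oxidation; the aryl group, electron-rich through its ortho and para methoxy groups, migrates in preference to hydrogen to give formate 2, and residual peracid is reduced in the wash before methanolysis, so the oxidisable phenol 3 never meets the oxidant.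

**Step 2**  
Reactants: 3 5-bromo-2,4-dimethoxyphenol  
Product: 4 1-(benzyloxy)-5-bromo-2,4-dimethoxybenzene  
Conditions: BnBr, K2CO3, DMF, rt  
Reagents that add atoms: benzyl bromide, BrCc1ccccc1  
Why: Williamson ether synthesis on a phenoxide with a reactive benzylic halide; benzyl is chosen because the hydrogenation of step 12 removes it.

**Step 3**  
Reactants: 4 1-(benzyloxy)-5-bromo-2,4-dimethoxybenzene  
Product: 7 5-(benzyloxy)-2,4-dimethoxyphenol, via aryllithium 5 (not isolated), via dimethyl arylboronate 6 (not isolated)  
Conditions: n-BuLi, THF, −78 °C; B(OMe)3, −78 °C to rt; then AcOH, 30% H2O2, 0 °C to rt  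
Reagents that add atoms: hydrogen peroxide, OO (oxygen of the new phenol); trimethyl borate, COB(OC)OC (boron and methoxy groups of 6 only); n-butyllithium, [Li]CCCC (lithium of 5 only)  
Why: bromine–lithium exchange at −78 °C is faster than deprotonation next to the benzyl ether, the aryllithium is trapped as the boronate, and peroxide oxidation with 1,2-shift of the aryl group from boron to oxygen gives the phenol (borylation–oxidation of an aryl halide); the second ring A oxygen thus appears free while the first stays benzylated.

**Step 4**  
Reactants: 7 5-(benzyloxy)-2,4-dimethoxyphenol  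
Product: 9 2-(benzyloxy)-6-hydroxy-3,5-dimethoxybenzaldehyde, via salicyl alcohol 8 (not isolated)  
Conditions: MgCl2, Et3N, (CH2O)n, MeCN, reflux; aq HCl work-up  
Reagents that add atoms: formaldehyde (from paraformaldehyde), C=O  
Why: magnesium-mediated ortho-formylation of a phenol (Casnati–Skattebøl reaction); the magnesium phenoxide delivers formaldehyde to the only free ortho position, ring A C6 between OH and OBn, and the alkoxide of 8 passes hydride to a second formaldehyde, while the carbon between the two methoxy groups is meta to the phenoxide and is not reached.

**Step 5**  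
Reactants: 9 2-(benzyloxy)-6-hydroxy-3,5-dimethoxybenzaldehyde; 10 1-bromo-3-iodobenzene  
Product: 11 2-(benzyloxy)-6-(3-bromophenoxy)-3,5-dimethoxybenzaldehyde  
Conditions: CuI (10 mol%), picolinic acid (20 mol%), K3PO4, DMSO, 90 °C  
Reagents that add atoms: none  
Why: Ullmann-type copper-catalysed diaryl ether synthesis; copper activates the C–I bond of 10 well before its C–Br bond, so the bromine needed in step 11 is kept, and the picolinate ligand tolerates phenols with two ortho substituents.

**Step 6**  
Reactants: 11 2-(benzyloxy)-6-(3-bromophenoxy)-3,5-dimethoxybenzaldehyde  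
Product: 12 2-(benzyloxy)-4-(3-bromophenoxy)-3-ethenyl-1,5-dimethoxybenzene  
Conditions: Ph3PCH3Br, KOtBu, THF, 0 °C to rt  
Reagents that add atoms: methylenetriphenylphosphorane (made in the flask from methyltriphenylphosphonium bromide and KOtBu), C=P(c1ccccc1)(c1ccccc1)c1ccccc1  
Why: Wittig methylenation; the aldehyde is non-enolisable, the small unstabilised ylide reaches a carbonyl flanked by two ortho ethers, and the aryl bromide is inert to it.

**Step 7**  
Reactants: 13 4-(benzyloxy)-3-hydroxybenzaldehyde; 14 1,4-diiodobenzene  
Product: 15 4-(benzyloxy)-3-(4-iodophenoxy)benzaldehyde  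
Conditions: 14 (3 equiv), CuI (10 mol%), picolinic acid (20 mol%), K3PO4, DMSO, 80 °C  
Reagents that add atoms: none  
Why: Ullmann-type copper-catalysed diaryl ether synthesis; the excess of symmetric 14 favours mono-arylation, and the product iodide, now para to an aryloxy donor, is less reactive than 14.

**Step 8**  
Reactants: 15 4-(benzyloxy)-3-(4-iodophenoxy)benzaldehyde  
Product: 17 4-(benzyloxy)-3-(4-iodophenoxy)phenol, via aryl formate 16 (not isolated)  
Conditions: mCPBA, CH2Cl2, 0 °C to rt; aq Na2S2O3/NaHCO3 wash; then K2CO3 (cat.), MeOH, rt  
Reagents that add atoms: mCPBA (3-chloroperoxybenzoic acid), O=C(OO)c1cccc(Cl)c1  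
Why: Dakin-type Baeyer–Villiger oxidation; the para benzyloxy group makes the aryl group the migrating group, formate 16 is methanolysed, and the thiosulfate wash returns any aryl iodide oxidised at iodine.

**Step 9**  
Reactants: 17 4-(benzyloxy)-3-(4-iodophenoxy)phenol  
Product: 18 4-(benzyloxy)-3-(4-iodophenoxy)phenyl trifluoromethanesulfonate  
Conditions: Tf2O, pyridine, CH2Cl2, 0 °C  
Reagents that add atoms: trifluoromethanesulfonic anhydride, O=S(=O)(OS(=O)(=O)C(F)(F)F)C(F)(F)F  
Why: O-sulfonylation of a phenol; 18 now carries two electrophiles of graded reactivity, C–I for step 10 and C–OTf for step 11.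

**Step 10**  
Reactants: 12 2-(benzyloxy)-4-(3-bromophenoxy)-3-ethenyl-1,5-dimethoxybenzene; 18 4-(benzyloxy)-3-(4-iodophenoxy)phenyl trifluoromethanesulfonate  
Product: 20 4-(benzyloxy)-3-(4-{2-[2-(benzyloxy)-6-(3-bromophenoxy)-3,5-dimethoxyphenyl]ethyl}phenoxy)phenyl trifluoromethanesulfonate, via B-alkyl-9-BBN borane 19 (not isolated)  
Conditions: 12, 9-BBN, THF, 0 to 40 °C; then 18, Pd(dppf)Cl2·CH2Cl2 (5 mol%), AsPh3 (5 mol%), Cs2CO3, DMF/THF/H2O, rt  
Reagents that add atoms: 9-borabicyclo[3.3.1]nonane, B1C2CCCC1CCC2 (boron and bicycle of 19 only)  
Why: anti-Markovnikov hydroboration puts boron on the terminal carbon, and the B-alkyl Suzuki–Miyaura coupling of 19 then takes place at the C–I bond of 18, the only carbon–(pseudo)halogen bond that adds to zerovalent palladium at room temperature; the ring D bromide and the electron-rich ring C triflate need heating and are kept for step 11.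

**Step 11**  
Reactants: 20 4-(benzyloxy)-3-(4-{2-[2-(benzyloxy)-6-(3-bromophenoxy)-3,5-dimethoxyphenyl]ethyl}phenoxy)phenyl trifluoromethanesulfonate; 21 (E)-1,2-bis(tributylstannyl)ethene  
Product: 23 18-membered macrocyclic E-stilbene (as 20, but ring C C3 and ring D C3 joined by an (E)-CH=CH unit in place of OTf and Br; benzyl ethers on ring A C1–O and ring C C6–O, OMe on ring A C2 and C4), via ring D vinylstannane 22 (not isolated)  
Conditions: Pd(PPh3)4 (20 mol%), LiCl (6 equiv), BHT (cat.), 1,4-dioxane, 100 °C; 20 added by syringe pump over 16 h to 21 (1.1 equiv) and the catalyst, final 2 mM  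
Reagents that add atoms: none  
Why: A Stille coupling run twice on one ethene linchpin (stitching macrocyclisation); the closest known reaction type is the Pd(PPh3)4/LiCl coupling of aryl bromides and aryl triflates with vinylstannanes. Zerovalent palladium should insert first into the ring D C–Br bond, which with triphenylphosphine ligands is more reactive than the electron-rich ring C triflate; transmetalation of one tin end of 21 and reductive elimination form the CH–ring D C3 bond and give 22. Oxidative addition at the ring C C–OTf bond follows, LiCl turning the arylpalladium triflate into the chloride that transmetalates; the tin now sits in the same molecule, so this transmetalation is intramolecular and passes through a 19-membered palladacycle. Reductive elimination forms the ring C C3–CH bond and closes the 18-membered ring by an sp2–sp2 coupling in which both new bonds are endocyclic. No stereocentre is formed, and the E geometry is carried over from 21 because vinyl transfer from tin and reductive elimination both go with retention. The selectivity needed is ring closure over oligomerisation and over capture of 22 by a second molecule of 21. It is secured by the slow addition of 20, which keeps 20 and 22 at low stationary concentration, by the near-stoichiometric amount of 21 at millimolar dilution, and by the graded reactivity of bromide and triflate, which lets 22 form before the second site is engaged. The para and meta arene links and the two diaryl ether angles fold the chain into a loop that an E-alkene between two meta-substituted rings can span.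

**Step 12**  
Reactants: 23 18-membered macrocyclic E-stilbene  
Product: 24 18-membered macrocyclic bisphenol (CH2CH2 bridge between ring C C3 and ring D C3; OH on ring A C1 and ring C C6; OMe on ring A C2 and C4)  
Conditions: H2 (1–3 atm), Pd/C (10% palladium on carbon), EtOAc/MeOH, rt  
Reagents that add atoms: none  
Why: heterogeneous catalytic hydrogenation; the diarylethene is saturated and both benzyl ethers are hydrogenolysed in the same operation, while diaryl and methyl ethers are inert.

**Step 13**  
Reactants: 24 18-membered macrocyclic bisphenol  
Product: 25 CNP0332646.0 (the 2-methoxy-1,4-benzoquinone macrocycle)  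
Conditions: PhI(OAc)2 (1.05 equiv), MeCN/H2O (2:1), 0 °C  
Reagents that add atoms: water, O  
Why: oxidative demethylation of a para-methoxyphenol with a trivalent iodine reagent; the more electron-rich ring A phenol binds to iodine, water adds at C4 para to it and methanol is lost, giving the 1,4-quinone with C2–OMe and C5–OAr untouched, whereas the ring C phenol has no para oxygen and should react more slowly with one equivalent at 0 °C.

## Compound list

1 | 5-bromo-2,4-dimethoxybenzaldehyde | COc1cc(OC)c(Br)cc1C=O | starting material  
2 | 5-bromo-2,4-dimethoxyphenyl formate | COc1cc(OC)c(Br)cc1OC=O | intermediate (not isolated)  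
3 | 5-bromo-2,4-dimethoxyphenol | COc1cc(OC)c(Br)cc1O | intermediate  
4 | 1-(benzyloxy)-5-bromo-2,4-dimethoxybenzene | COc1cc(OC)c(Br)cc1OCc1ccccc1 | intermediate  
5 | [5-(benzyloxy)-2,4-dimethoxyphenyl]lithium | COc1cc(OC)c([Li])cc1OCc1ccccc1 | intermediate (not isolated)  
6 | dimethyl [5-(benzyloxy)-2,4-dimethoxyphenyl]boronate | COc1cc(OC)c(B(OC)OC)cc1OCc1ccccc1 | intermediate (not isolated)  
7 | 5-(benzyloxy)-2,4-dimethoxyphenol | COc1cc(OC)c(O)cc1OCc1ccccc1 | intermediate  
8 | 3-(benzyloxy)-2-(hydroxymethyl)-4,6-dimethoxyphenol (as its magnesium salt) | COc1cc(OC)c(O)c(CO)c1OCc1ccccc1 | intermediate (not isolated)  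
9 | 2-(benzyloxy)-6-hydroxy-3,5-dimethoxybenzaldehyde | COc1cc(OC)c(O)c(C=O)c1OCc1ccccc1 | intermediate  
10 | 1-bromo-3-iodobenzene | Brc1cccc(I)c1 | starting material  
11 | 2-(benzyloxy)-6-(3-bromophenoxy)-3,5-dimethoxybenzaldehyde | COc1cc(OC)c(Oc2cccc(Br)c2)c(C=O)c1OCc1ccccc1 | intermediate  
12 | 2-(benzyloxy)-4-(3-bromophenoxy)-3-ethenyl-1,5-dimethoxybenzene | COc1cc(OC)c(Oc2cccc(Br)c2)c(C=C)c1OCc1ccccc1 | intermediate  
13 | 4-(benzyloxy)-3-hydroxybenzaldehyde | O=Cc1ccc(OCc2ccccc2)c(O)c1 | starting material  
14 | 1,4-diiodobenzene | Ic1ccc(I)cc1 | starting material  
15 | 4-(benzyloxy)-3-(4-iodophenoxy)benzaldehyde | O=Cc1ccc(OCc2ccccc2)c(Oc2ccc(I)cc2)c1 | intermediate  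
16 | 4-(benzyloxy)-3-(4-iodophenoxy)phenyl formate | O=COc1ccc(OCc2ccccc2)c(Oc2ccc(I)cc2)c1 | intermediate (not isolated)  
17 | 4-(benzyloxy)-3-(4-iodophenoxy)phenol | Oc1ccc(OCc2ccccc2)c(Oc2ccc(I)cc2)c1 | intermediate  
18 | 4-(benzyloxy)-3-(4-iodophenoxy)phenyl trifluoromethanesulfonate | FC(F)(F)S(=O)(=O)Oc1ccc(OCc2ccccc2)c(Oc2ccc(I)cc2)c1 | intermediate  
19 | 9-{2-[2-(benzyloxy)-6-(3-bromophenoxy)-3,5-dimethoxyphenyl]ethyl}-9-borabicyclo[3.3.1]nonane | COc1cc(OC)c(Oc2cccc(Br)c2)c(CCB2C3CCCC2CCC3)c1OCc1ccccc1 | intermediate (not isolated)  
20 | 4-(benzyloxy)-3-(4-{2-[2-(benzyloxy)-6-(3-bromophenoxy)-3,5-dimethoxyphenyl]ethyl}phenoxy)phenyl trifluoromethanesulfonate | COc1cc(OC)c(Oc2cccc(Br)c2)c(CCc2ccc(cc2)Oc2cc(OS(=O)(=O)C(F)(F)F)ccc2OCc2ccccc2)c1OCc1ccccc1 | intermediate  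
21 | (E)-1,2-bis(tributylstannyl)ethene | CCCC[Sn](CCCC)(CCCC)/C=C/[Sn](CCCC)(CCCC)CCCC | starting material  
22 | 4-(benzyloxy)-3-{4-[2-(2-(benzyloxy)-3,5-dimethoxy-6-{3-[(E)-2-(tributylstannyl)ethenyl]phenoxy}phenyl)ethyl]phenoxy}phenyl trifluoromethanesulfonate | COc1cc(OC)c(Oc2cccc(/C=C/[Sn](CCCC)(CCCC)CCCC)c2)c(CCc2ccc(cc2)Oc2cc(OS(=O)(=O)C(F)(F)F)ccc2OCc2ccccc2)c1OCc1ccccc1 | intermediate (not isolated)  
23 | 18-membered macrocyclic E-stilbene, bis(benzyl ether) | COc1cc(OC)c2c(c1OCc1ccccc1)CCc1ccc(cc1)Oc1cc(ccc1OCc1ccccc1)/C=C/c1cccc(c1)O2 | intermediate  
24 | 18-membered macrocyclic bisphenol | COc1cc(OC)c2c(c1O)CCc1ccc(cc1)Oc1cc(ccc1O)CCc1cccc(c1)O2 | intermediate  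
25 | CNP0332646.0 | COC1=CC(=O)C2=C(CCc3ccc(cc3)Oc3cc(ccc3O)CCc3cccc(c3)O2)C1=O | target  

## Step count and least certain steps

Total step count: 13. Longest linear sequence: 10 steps (steps 1–6, then 10–13); the ring B–ring C fragment takes 3 steps (7–9).

**Step 11 (key step).** The most likely failure is oligomerisation: the stannane of 22 is captured by an arylpalladium bromide from a second molecule of 20, or the arylpalladium species from 22 is captured by a second molecule of 21, before the slow oxidative addition at the electron-rich triflate allows ring closure. The fixed E geometry also leaves the closing chain little freedom. The fallback closes the ring at the central C=C instead. Setting out from 20, a twofold Stille vinylation with tributyl(vinyl)stannane (Pd(PPh3)4, LiCl, 1,4-dioxane, 100 °C) should give bis-styrene F1. Ring-closing metathesis of F1 with the second-generation Grubbs catalyst, (H2IMes)(PCy3)Cl2Ru=CHPh, in dilute toluene with loss of ethene should then give the macrocyclic stilbene in whichever geometry the ring prefers, that is 23 itself or the Z-configured macrocyclic stilbene F2. Either is hydrogenated under the conditions of step 12, and the route is rejoined at 24.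

**Step 5.** The phenoxide of 9 is deactivated by its ortho formyl group and hindered by two ortho substituents, so the arylation may be slow; prolonged heating would then erode the iodide-over-bromide selectivity and degrade the aldehyde. The fallback is a metal-free arylation. Setting out from 10, oxidation at iodine with mCPBA and TsOH in MeCN and trapping with 1,3,5-trimethoxybenzene should give (3-bromophenyl)(2,4,6-trimethoxyphenyl)iodonium tosylate F3. Treating 9 with F3 and K2CO3 in MeCN at rt to 50 °C should transfer the 3-bromophenyl group to the phenoxide by ligand coupling at trivalent iodine, the trimethoxyphenyl group leaving with the iodine. The route is rejoined at 11.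

**Step 10.** If transmetalation of the bulky alkylborane is slow, oxidative addition at the ring D C–Br bond of 19 or 20 (less likely at the triflate) may compete with that at the ring B C–I bond and lead to over-coupling. The fallback brings the bromide in only after the palladium step. Setting out from 9, protection with MOMCl and iPr2NEt should give MOM ether F4, and Wittig methylenation as in step 6 styrene F5. Hydroboration with 9-BBN gives alkylborane F6, which is not isolated and is coupled with 18 under the conditions of step 10, now with no bromide in the flask, to give bibenzyl triflate F7. HCl in MeOH/THF removes the MOM group to give phenol F8. Chan–Lam arylation of F8 with (3-bromophenyl)boronic acid (Cu(OAc)2, pyridine, 4 Å molecular sieves, CH2Cl2, air, rt) leaves the triflate alone, and the route is rejoined at 20.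

**Step 13.** Both phenols of 24 are exposed to the oxidant, so the ring C phenol may be dearomatised at its para carbon, or water, acetate or a phenol may add to the new quinone. The fallback masks the ring C phenol first. Setting out from 24, TBSCl and imidazole in DMF at 0 °C should silylate the less hindered ring C phenol (the ring A phenol is flanked by OMe and the CH2CH2 chain) and give mono-silyl ether F9. Oxidation with PhI(OAc)2 in MeCN/H2O then gives silylated quinone F10, and HF·pyridine in THF removes the silyl group under non-basic conditions. The route is rejoined at 25.

## Further compounds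

F1 | step 11 | 4-(benzyloxy)-3-(4-{2-[2-(benzyloxy)-6-(3-ethenylphenoxy)-3,5-dimethoxyphenyl]ethyl}phenoxy)-1-ethenylbenzene | COc1cc(OC)c(Oc2cccc(C=C)c2)c(CCc2ccc(cc2)Oc2cc(C=C)ccc2OCc2ccccc2)c1OCc1ccccc1  
F2 | step 11 | Z isomer of macrocyclic stilbene 23 | COc1cc(OC)c2c(c1OCc1ccccc1)CCc1ccc(cc1)Oc1cc(ccc1OCc1ccccc1)/C=C\c1cccc(c1)O2  
F3 | step 5 | (3-bromophenyl)(2,4,6-trimethoxyphenyl)iodonium 4-methylbenzenesulfonate | COc1cc(OC)c([I+]c2cccc(Br)c2)c(OC)c1.Cc1ccc(cc1)S(=O)(=O)[O-]  
F4 | step 10 | 2-(benzyloxy)-3,5-dimethoxy-6-(methoxymethoxy)benzaldehyde | COCOc1c(OC)cc(OC)c(OCc2ccccc2)c1C=O  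
F5 | step 10 | 2-(benzyloxy)-3-ethenyl-1,5-dimethoxy-4-(methoxymethoxy)benzene | COCOc1c(OC)cc(OC)c(OCc2ccccc2)c1C=C  
F6 | step 10 | 9-{2-[2-(benzyloxy)-3,5-dimethoxy-6-(methoxymethoxy)phenyl]ethyl}-9-borabicyclo[3.3.1]nonane | COCOc1c(OC)cc(OC)c(OCc2ccccc2)c1CCB1C2CCCC1CCC2  
F7 | step 10 | 4-(benzyloxy)-3-(4-{2-[2-(benzyloxy)-3,5-dimethoxy-6-(methoxymethoxy)phenyl]ethyl}phenoxy)phenyl trifluoromethanesulfonate | COCOc1c(OC)cc(OC)c(OCc2ccccc2)c1CCc1ccc(cc1)Oc1cc(OS(=O)(=O)C(F)(F)F)ccc1OCc1ccccc1  
F8 | step 10 | 4-(benzyloxy)-3-(4-{2-[2-(benzyloxy)-6-hydroxy-3,5-dimethoxyphenyl]ethyl}phenoxy)phenyl trifluoromethanesulfonate | COc1cc(OC)c(OCc2ccccc2)c(CCc2ccc(cc2)Oc2cc(OS(=O)(=O)C(F)(F)F)ccc2OCc2ccccc2)c1O  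
F9 | step 13 | ring C tert-butyldimethylsilyl ether of bisphenol 24 | COc1cc(OC)c2c(c1O)CCc1ccc(cc1)Oc1cc(ccc1O[Si](C)(C)C(C)(C)C)CCc1cccc(c1)O2  
F10 | step 13 | ring C tert-butyldimethylsilyl ether of 25 | COC1=CC(=O)C2=C(CCc3ccc(cc3)Oc3cc(ccc3O[Si](C)(C)C(C)(C)C)CCc3cccc(c3)O2)C1=O  
A1 | alternative 1 | ring C benzyl ether of the target quinone | COC1=CC(=O)C2=C(CCc3ccc(cc3)Oc3cc(ccc3OCc3ccccc3)CCc3cccc(c3)O2)C1=O  
A2 | alternative 1 | macrocyclic 2-alkyl-3-aryloxy-4-hydroxy-4-(methoxyethynyl)cyclobut-2-enone (racemic) | COC#CC1(O)C(=O)C2=C1Oc1cccc(c1)CCc1ccc(OCc3ccccc3)c(c1)Oc1ccc(CC2)cc1  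
A3 | alternative 1 | macrocyclic 3-alkyl-4-aryloxycyclobut-3-ene-1,2-dione | O=C1C(=O)C2=C1Oc1cccc(c1)CCc1ccc(OCc3ccccc3)c(c1)Oc1ccc(CC2)cc1  
A4 | alternative 2 | target macrocycle with two chlorines on ring B and one bromine on ring C | COC1=CC(=O)C2=C(CCc3cc(Cl)c(c(Cl)c3)Oc3cc(cc(Br)c3O)CCc3cccc(c3)O2)C1=O  
A5 | alternative 2 | open-chain quinone with 3,5-dichloro-4-hydroxyphenyl (ring B) and 3,5-dibromo-4-hydroxyphenyl (ring C) | COC1=CC(=O)C(Oc2cccc(CCc3cc(Br)c(O)c(Br)c3)c2)=C(CCc2cc(Cl)c(O)c(Cl)c2)C1=O  
A6 | alternative 3 | 18-membered ortho-hydroxyaryl benzyl ketone macrocycle | COc1cc(OC)c2c(c1O)C(=O)Cc1ccc(cc1)Oc1cc(ccc1OCc1ccccc1)CCc1cccc(c1)O2  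
A7 | alternative 3 | 20-membered aryl arylacetate macrolactone | COc1cc(OC)c2cc1OC(=O)Cc1ccc(cc1)Oc1cc(ccc1OCc1ccccc1)CCc1cccc(c1)O2  
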